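Readings and results are calculated for substances that don't exist; the scatter is artificial.

Slowness was the first thing we disputed: how slowly may c(left-handed substrate) fall in this flask and still leave the wanted excess in time?

in all of them: precatalyst 1 mol%

| run | left-handed substrate | right-handed substrate | partner | remark | time |
|---|---|---|---|---|---|
| grey | 1.4 M | 1.4 M | 1.5 equiv | run made earlier |  |
| flask | 1.0 M | 1.0 M | 1.50 equiv |  | 30 min |

grey run (percent of the left-handed substrate and right-handed substrate together charged)

| time / min | right-handed substrate / % | left-handed substrate / % |
|---|---|---|
| 1.50 | 49.9 | 33.6 |
| 5.00 | 49.4 | 8.4 |
| 8.00 | 48.9 | 2.7 |
| 12.0 | 47.9 | 0.6 |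
| 20.0 | 46.5 | 0 |
| 25.0 | 45.1 | 0.3 |
| 30.0 | 43.5 | 0.2 |

(each reading ± 0.3 percentage points)

* whether the excess of right-handed substrate over left-handed substrate among what is left of the two reaches 98% by 30 min (no / yes)
* the highest excess of right-handed substrate over left-handed substrate among what is left of the two up to 30 min

- catalyst is single-handed; left-handed substrate and right-handed substrate are mirror images of each other, charged as a racemate, each of them at the stated concentration
- no earlier run changes the charge of precatalyst; that part of a forecast is a guess

My own reckoning treats the fall as a plain exponential (pseudo-first-order). The wanted excess means c(left-handed substrate) has come down to 1.01% of c(right-handed substrate). With the right-handed substrate held at its charge, a first round gives 0.153 min⁻¹ over the 30 min allowed. Going round once more, I put in the grey run's 43.5% of right-handed substrate at 30.0 min, and that raises the figure to 0.158 min⁻¹. This is the needed pace, the first-order rate constant of the left-handed substrate that brings the wanted excess just at the longest time allowed.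

The grey run's first two left-handed readings give a pace of 0.396 min⁻¹, 2.51 times the needed pace, but that run is more concentrated and no run shows what dilution does. The forecast's lowest guess, 0.19 per minute, still clears the needed pace, and its first-round threshold is close to mine: “Reaching 98% needs only k > 0.15 /min, which is likely.”

So the two of us parted over the top. One held that the fall simply continues, and the forecast, yes and 99.6%, is that side's number. The other took the grey run's late 0.3% and 0.2% as a real floor of left-handed substrate, which gives a top of 99.1%, though those readings stand against a scatter of 0.3 percentage points.

The flask gives yes and 99.9%, and it reaches the wanted excess at 19.7 min, with 48.1% of right-handed substrate left. Over that stretch the flask's average pace comes to 0.236 min⁻¹, faster than the needed pace by a factor of 1.49. The floor view stays right on the first question, since its figure stands above the wanted excess, but the top of this flask lies above that figure, and the left-handed substrate in this flask keeps falling, from 1.69% at 15.0 min to 0.0221% at 30.0 min.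

    partner + catalyst + left-handed substrate → catalyst + left-handed product (k = 280 L² mol⁻² min⁻¹)
    partner + catalyst + right-handed substrate → catalyst + right-handed product (k = 2.40 L² mol⁻² min⁻¹)
    partner + precatalyst → catalyst + spent reagent (k = 0.0330 L mol⁻¹ min⁻¹)
    partner ⇌ dormant form (K = 0.390, k = 0.240 min⁻¹)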